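The level of homo dimer stood still once reached in the zeta, theta and eta runs while the first product faded, so each unit of substrate took its route early.

| flask | substrate | reagent | remark | time |
|---|---|---|---|---|
| zeta | 20 mM | 30 mM | run made earlier |  |
| theta | 20 mM | 42 mM | run made earlier |  |
| eta | 20 mM | 66 mM | run made earlier |  |
| elm | 20 mM (fed, over 2.5 d) | 30.0 mM | all else is in the flask from the start; the feed brings no volume worth counting | 12 d |
| maple | 20 mM | 30.0 mM | everything together at the start | 12 d |
| oak | 20 mM | 30.0 mM (fed, over 2.5 d) | all else is in the flask from the start; the feed brings no volume worth counting | 12 d |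

| run | time / d | homo dimer / % | first product / % |
|---|---|---|---|
| zeta | 0.625 | 77.8 | 10.1 |
| zeta | 1.04 | 79.7 | 9.9 |
| zeta | 2.08 | 80.9 | 6.6 |
| zeta | 4.00 | 81.3 | 2.9 |
| zeta | 8.00 | 80.7 | 0 |
| theta | 2.08 | 76.6 | 5.4 |
| theta | 4.00 | 75.8 | 1.5 |
| theta | 6.00 | 75.8 | 0 |
| theta | 8.00 | 76.4 | 1.1 |
| theta | 10.0 | 76.6 | 0.1 |
| eta | 0.833 | 68.1 | 12.3 |
| eta | 1.67 | 68.4 | 5.5 |
| eta | 2.50 | 67.1 | 1.6 |
| eta | 5.00 | 68.2 | 0.9 |
| eta | 10.0 | 69.0 | 0 |

(each reading ± 0.5 percentage points)

1. the flask that comes out highest in amount of homo dimer, in percent of the substrate charged, or "all alike" when all lie within 1.5 percentage points (elm / maple / oak / all alike)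
2. homo dimer at the end, in percent of the substrate charged, elm
3. homo dimer at the end, in percent of the substrate charged, maple
4. homo dimer at the end, in percent of the substrate charged, oak

- percent here means substrate units held: one homo dimer counts as two

I read that level as a contest. Substrate pairs with itself at a rate that goes with its square, and reagent captures it at a rate that goes with its first power (pseudo-first-order). Zeta's plateau of 81.0% leaves 19.0% undimerised, and from that scattered level I took 1.39 mM at 30 mM of reagent as the crossover, the substrate concentration at which the two routes run equally fast. The reckoning was this: in a batch the undimerised part is the crossover over the charge, times the logarithm of one plus the charge over the crossover. The crossover grows in step with reagent, so scaled to eta's reagent it gives 69.1% of dimer, and eta's late readings averaged 68.1%.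

Zeta's first reading still had 3.2 percentage points of dimer to come, so about 1.33 mM of substrate stood there, a scattered reading. That gives a capture rate of 1.04 d⁻¹. The ladder then runs: dimerisation of the full charge in 0.0670 d, capture in 0.962 d, and the feed over 2.5 d.

I expected maple, which repeats zeta, to give 81.0%. In elm, with reagent taken as charged, substrate should hold near 2.65 mM, above the crossover, so 65.6% dimerises. In oak, substrate falls inversely with time as the crossover rises with time, so capture runs steadily and takes one crossover over the feed, leaving 93.0%.

The forecast named oak, with 66%, 81% and 94% for elm, maple and oak, holding that “substrate dimerises before much reagent arrives”.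

The flasks gave 65.5% for elm, 81.0% for maple and 94.1% for oak, so oak stood highest.

    substrate + reagent → first product + by-product (k = 1.30 M⁻¹ h⁻¹)
    reagent + first product → double product + by-product (k = 1.00 M⁻¹ h⁻¹)
    2 substrate → homo dimer (k = 14.0 M⁻¹ h⁻¹)
    substrate + by-product ⇌ idle adduct, settled at all times (K = 42.0 M⁻¹)

Elm's substrate averaged 2.51 mM over the first 2.5 d, above the crossover, and that level gives 64.4% dimerised. In a neighbour of elm, the same flask with 7.5 mM of reagent, the crossover falls to 0.348 mM and substrate should hold near 3.10 mM, which gives 89.9%. The computed flask gave 88.9%.

Readings and results were computed for an exercise.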